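The synthesis rests on cutting the trans-decalin (labdane numbering) at C5–C6 and C1–C10, the two bonds that flank the C5–C10 ring fusion between the C6 carbinol of ring B and the C2 oxygen of ring A. In step 13 a Lewis acid activates a C6 aldehyde, C5 of a conjugated diene attacks it, and the C10 allyl cation so formed is trapped by a C1 enol silane: both rings, two C–C bonds and the C5, C6 and C10 stereocentres arise in one operation from a single C7 silyloxy stereocentre. The precursor is an acyclic (2S,3Z,5E)-2-silyloxy-3,5,9-trienal with a terminal TBS enol ether and a silyl-protected hydroxyethyl branch at C9.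

Key step: step 13

Remarks on the chemistry
- Numbering: labdane numbering is used for every intermediate. In the acyclic compounds the aldehyde carbon is C6, the silyloxy carbon C7, the tetrasubstituted alkene C8=C9, the trisubstituted alkene C10=C5, and the enol silane C1=C2.
- Stereochemical bookkeeping: the trienal must be the 2S isomer (C7), which becomes 7α. Boronate 17 is Z by the sequence rule (C ranks above B) although it has the geometry that becomes 5E in 18.
- Precursor design: C12 is carried as a TIPS ether and not as an ester. An ester would be a second Lewis-basic site in step 13 and could not be removed later beside three acetates. The TIPS ether leaves together with the C7 TIPS group in step 15.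
- Precursor design: the C6 oxygen travels as a pivalate, so the aldehyde can be unmasked without acid or fluoride (steps 11 and 12) after the enol silane is in place.
- Assumption: amide 3, prop-1-yn-1-yllithium 13 and B-methoxy-9-BBN are bought.
- Assumption: the sense of the transfer hydrogenation in step 3 is assigned by analogy with alkynyl methyl ketones and should be confirmed by Mosher analysis of 6.

Step 1
Reactants: 1 but-3-yn-1-ol
Product: 2 (but-3-yn-1-yloxy)triisopropylsilane
Conditions: TIPSCl, imidazole, CH2Cl2, 0 °C → rt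
Reagents that add atoms: triisopropylsilyl chloride, CC(C)[Si](Cl)(C(C)C)C(C)C
Why: Imidazole-promoted silylation of a primary alcohol; the TIPS ether should survive the Grignard, amide base, aluminium hydride, Lewis acid and dissolving-metal steps that follow.

Step 2
Reactants: 2 (but-3-yn-1-yloxy)triisopropylsilane; 3 2-[(tert-butyldimethylsilyl)oxy]-N-methoxy-N-methylacetamide
Product: 5 1-[(tert-butyldimethylsilyl)oxy]-6-[(triisopropylsilyl)oxy]hex-3-yn-2-one, via lithium acetylide 4 (not isolated)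
Conditions: n-BuLi, THF, −78 °C; then 3, −78 → 0 °C; aq. NH4Cl
Reagents that add atoms: none
Why: Weinreb ketone synthesis: the lithium acetylide adds once to the N-methoxy-N-methylamide because the chelated tetrahedral intermediate persists until work-up, which should give the ynone (C6–C7 joined to C8≡C9–C11–C12).

Step 3
Reactants: 5 1-[(tert-butyldimethylsilyl)oxy]-6-[(triisopropylsilyl)oxy]hex-3-yn-2-one
Product: 6 (2S)-1-[(tert-butyldimethylsilyl)oxy]-6-[(triisopropylsilyl)oxy]hex-3-yn-2-ol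
Conditions: Ru(p-cymene)[(R,R)-TsDPEN] (1 mol %), i-PrOH, rt
Reagents that add atoms: none
Why: Noyori asymmetric transfer hydrogenation of an ynone: the Ru–H/N–H catalyst distinguishes the alkynyl group from the CH2OTBS group and delivers hydride to one carbonyl face, which sets C7 as S.

Step 4
Reactants: 6 (2S)-1-[(tert-butyldimethylsilyl)oxy]-6-[(triisopropylsilyl)oxy]hex-3-yn-2-ol
Product: 9 (2S,3Z)-4-iodo-3-methyl-6-[(triisopropylsilyl)oxy]hex-3-ene-1,2-diol, via cyclic alkenylmagnesium alkoxide 7 (not isolated), via 1-O-TBS iodo alcohol 8 (not isolated)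
Conditions: MeMgBr (3 equiv.), CuI (10 mol %), THF, −20 °C → rt; I2, −78 → 0 °C; aq. Na2S2O3; then crude 8, CSA (cat.), MeOH, 0 °C
Reagents that add atoms: methylmagnesium bromide, C[Mg]Br; iodine, II
Why: CuI-catalysed anti-carbomagnesiation of a propargylic alkoxide: methyl adds to C8 while magnesium is held at C9 in a five-membered chelate to the C7 oxygen, so iodinolysis with retention should give the Z-tetrasubstituted iodide (I cis to C7, CH3 cis to C11), and acidic methanol then frees the primary hydroxyl without touching C7 or the primary TIPS ether.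

Step 5
Reactants: 9 (2S,3Z)-4-iodo-3-methyl-6-[(triisopropylsilyl)oxy]hex-3-ene-1,2-diol
Product: 10 (2S,3Z)-2-hydroxy-4-iodo-3-methyl-6-[(triisopropylsilyl)oxy]hex-3-en-1-yl 2,2-dimethylpropanoate
Conditions: PivCl, pyridine, CH2Cl2, −20 → 0 °C
Reagents that add atoms: pivaloyl chloride, CC(C)(C)C(=O)Cl
Why: Selective acylation of the primary hydroxyl beside the hindered secondary allylic one; the pivalate has no α-hydrogen, so it should survive the amide base of step 10 and leave under DIBAL-type reduction in step 11.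

Step 6
Reactants: 10 (2S,3Z)-2-hydroxy-4-iodo-3-methyl-6-[(triisopropylsilyl)oxy]hex-3-en-1-yl 2,2-dimethylpropanoate
Product: 11 (2S,3Z)-4-iodo-3-methyl-2,6-bis[(triisopropylsilyl)oxy]hex-3-en-1-yl 2,2-dimethylpropanoate
Conditions: TIPSOTf, 2,6-lutidine, CH2Cl2, 0 °C → rt
Reagents that add atoms: triisopropylsilyl trifluoromethanesulfonate, CC(C)[Si](OS(=O)(=O)C(F)(F)F)(C(C)C)C(C)C
Why: Silyl triflate silylation of a hindered secondary allylic alcohol; the bulky, non-chelating C7 OTIPS group is the control element of step 13.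

Step 7
Reactants: 12 4-methylpent-3-en-2-one (mesityl oxide); 13 prop-1-yn-1-yllithium
Product: 16 4,4-dimethylhept-5-yn-2-one, via B-(prop-1-ynyl)-9-BBN 14 (not isolated), via enol borinate 15 (not isolated)
Conditions: 13, B-MeO-9-BBN, THF, −78 °C; BF3·OEt2, −78 °C → rt; then 12, pentane, rt; H2O
Reagents that add atoms: none
Why: Conjugate alkynylation of an enone by a B-alkynyl-9-BBN through a six-membered transition state that requires the s-cis enone; mesityl oxide is held s-cis by its cis β-methyl group, so the propynyl group should go to the β-carbon and build the C4 quaternary centre with the C2 ketone already in place.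

Step 8
Reactants: 16 4,4-dimethylhept-5-yn-2-one
Product: 17 (5Z)-4,4-dimethyl-6-(4,4,5,5-tetramethyl-1,3,2-dioxaborolan-2-yl)hept-5-en-2-one
Conditions: B2pin2, CuCl (5 mol %), Xantphos (5 mol %), NaOt-Bu (10 mol %), MeOH (2 equiv.), THF, rt
Reagents that add atoms: bis(pinacolato)diboron, CC1(C)OB(OC1(C)C)B1OC(C)(C)C(C)(C)O1
Why: Copper-catalysed protoboration of an internal alkyne (syn borylcupration, then methanolysis of the C–Cu bond): boron should go to the methyl-bearing carbon remote from the quaternary centre and H adds cis, which fixes the C5=C10 geometry (boron trans to C4), and the phosphine–copper boryl should not add to the unactivated ketone.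

Step 9
Reactants: 11 (2S,3Z)-4-iodo-3-methyl-2,6-bis[(triisopropylsilyl)oxy]hex-3-en-1-yl 2,2-dimethylpropanoate; 17 (5Z)-4,4-dimethyl-6-(4,4,5,5-tetramethyl-1,3,2-dioxaborolan-2-yl)hept-5-en-2-one
Product: 18 (2S,3Z,5E)-3,5,7,7-tetramethyl-9-oxo-2-[(triisopropylsilyl)oxy]-4-{2-[(triisopropylsilyl)oxy]ethyl}deca-3,5-dien-1-yl 2,2-dimethylpropanoate
Conditions: Pd(OAc)2 (5 mol %), SPhos (10 mol %), K3PO4, THF/H2O (10:1), 50 °C
Reagents that add atoms: none
Why: Suzuki–Miyaura coupling with retention at both alkenyl carbons forms the C9–C10 bond of the 3Z,5E diene; a bulky biarylphosphine is chosen for the two hindered partners and the phosphate base should spare pivalate, ketone and silyl ethers.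

Step 10
Reactants: 18 (2S,3Z,5E)-3,5,7,7-tetramethyl-9-oxo-2-[(triisopropylsilyl)oxy]-4-{2-[(triisopropylsilyl)oxy]ethyl}deca-3,5-dien-1-yl 2,2-dimethylpropanoate
Product: 20 (2S,3Z,5E)-9-[(tert-butyldimethylsilyl)oxy]-3,5,7,7-tetramethyl-2-[(triisopropylsilyl)oxy]-4-{2-[(triisopropylsilyl)oxy]ethyl}deca-3,5,9-trien-1-yl 2,2-dimethylpropanoate, via lithium enolate 19 (not isolated)
Conditions: LiN(i-Pr)2, THF, −78 °C; TBSOTf, −78 °C; Et3N, aq. NaHCO3
Reagents that add atoms: tert-butyldimethylsilyl trifluoromethanesulfonate, CC(C)(C)[Si](C)(C)OS(=O)(=O)C(F)(F)F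
Why: Kinetic enolisation and O-silylation: the amide base should take a proton from the C1 methyl group and not from the neopentyl C3 methylene, the pivalate has no α-hydrogen, and C7–H is not acidic at −78 °C, so the terminal enol silane results.

Step 11
Reactants: 20 (2S,3Z,5E)-9-[(tert-butyldimethylsilyl)oxy]-3,5,7,7-tetramethyl-2-[(triisopropylsilyl)oxy]-4-{2-[(triisopropylsilyl)oxy]ethyl}deca-3,5,9-trien-1-yl 2,2-dimethylpropanoate
Product: 21 (2S,3Z,5E)-9-[(tert-butyldimethylsilyl)oxy]-3,5,7,7-tetramethyl-2-[(triisopropylsilyl)oxy]-4-{2-[(triisopropylsilyl)oxy]ethyl}deca-3,5,9-trien-1-ol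
Conditions: i-Bu2AlH, CH2Cl2, −78 °C; aq. potassium sodium tartrate
Reagents that add atoms: none
Why: Reductive cleavage of the pivalate by the aluminium hydride, a deprotection free of acid and fluoride that should leave the enol silane and both TIPS ethers intact.

Step 12
Reactants: 21 (2S,3Z,5E)-9-[(tert-butyldimethylsilyl)oxy]-3,5,7,7-tetramethyl-2-[(triisopropylsilyl)oxy]-4-{2-[(triisopropylsilyl)oxy]ethyl}deca-3,5,9-trien-1-ol
Product: 22 (2S,3Z,5E)-9-[(tert-butyldimethylsilyl)oxy]-3,5,7,7-tetramethyl-2-[(triisopropylsilyl)oxy]-4-{2-[(triisopropylsilyl)oxy]ethyl}deca-3,5,9-trienal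
Conditions: Dess–Martin periodinane, NaHCO3, CH2Cl2, 0 °C; used at once
Reagents that add atoms: none
Why: Buffered Dess–Martin oxidation of the primary alcohol; C7–H should lie in the plane of the tetrasubstituted alkene (A(1,3) strain), which disfavours enolisation and loss of the C7 configuration.

Step 13
Reactants: 22 (2S,3Z,5E)-9-[(tert-butyldimethylsilyl)oxy]-3,5,7,7-tetramethyl-2-[(triisopropylsilyl)oxy]-4-{2-[(triisopropylsilyl)oxy]ethyl}deca-3,5,9-trienal
Product: 23 (5S,6S,7S,10S)-6β-hydroxy-7α,12-bis[(triisopropylsilyl)oxy]-13,14,15,16-tetranorlabd-8-en-2-one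
Conditions: MeAlCl2 (2 equiv.), CH2Cl2 (0.005 M), −95 → −78 °C; Et3N/MeOH; aq. NaHCO3
Reagents that add atoms: none
Why: Proposed new method: MeAlCl2 binds the C6 aldehyde, C5 of the diene adds to the activated carbonyl, the positive charge is relayed into a C10–C9–C8 allyl cation, and C1 of the enol silane bonds to C10, after which loss of the TBS group to chloride leaves the C2 ketone; the closest known reaction type is the Lewis-acid aldehyde-initiated (Prins) cation–olefin bicyclisation terminated by an enol silane, which has not been relayed through a conjugated diene. Ring B closes 6-endo-trig at the C5=C10 alkene (C5–C6 bond), and ring A closes by attack of the enol silane terminus on the allyl cation at C10 with the enol π bond inside the new six-membered ring, C8 being out of reach because it would need an eight-membered ring. C5 and C10 are set together by anti addition across the E-C5=C10 alkene in a chair–chair array, which gives the trans fusion (5α-H, 10β-CH3). Their absolute sense comes from C7: A(1,2) strain with the C8 methyl group keeps the OTIPS group pseudoaxial, so the diene face that places H-5 cis to O-7 is used. C6 is set by the non-chelated carbonyl lying anti to the C7–O bond, which makes the new hydroxyl axial (6β). The step needs the intramolecular Prins path to win over Mukaiyama aldol addition: the direct aldol would require a ten-membered ring, high dilution suppresses the bimolecular one, and the enol silane out-competes chloride capture and proton loss at the cation.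

Step 14
Reactants: 23 (5S,6S,7S,10S)-6β-hydroxy-7α,12-bis[(triisopropylsilyl)oxy]-13,14,15,16-tetranorlabd-8-en-2-one
Product: 24 7α,12-bis[(triisopropylsilyl)oxy]-13,14,15,16-tetranorlabd-8-ene-2α,6β-diol
Conditions: Li, NH3(l), THF, MeOH, −78 °C; NH4Cl
Reagents that add atoms: none
Why: Dissolving-metal reduction of the ketone (ketyl, then protonation of the carbanion) should give the thermodynamically preferred equatorial 2α-alcohol, because a 2β-hydroxyl would be 1,3-diaxial to both the C4 and C10 methyl groups, whereas a hydride reagent would attack from the open α face and give the axial epimer; the isolated tetrasubstituted alkene and the silyl ethers should not be reduced at −78 °C.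

Step 15
Reactants: 24 7α,12-bis[(triisopropylsilyl)oxy]-13,14,15,16-tetranorlabd-8-ene-2α,6β-diol
Product: 25 13,14,15,16-tetranorlabd-8-ene-2α,6β,7α,12-tetrol
Conditions: TBAF, THF, rt → 45 °C
Reagents that add atoms: none
Why: Fluoride-mediated desilylation removes the secondary C7 and the primary C12 TIPS ethers in one operation.

Step 16
Reactants: 25 13,14,15,16-tetranorlabd-8-ene-2α,6β,7α,12-tetrol
Product: 26 12-iodo-13,14,15,16-tetranorlabd-8-ene-2α,6β,7α-triol
Conditions: PPh3, I2, imidazole (premixed), THF/MeCN, 0 °C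
Reagents that add atoms: iodine, II
Why: Appel-type iodination is selective for the primary C12 hydroxyl over the three hindered secondary ones, and premixing PPh3 with I2 keeps free iodine away from the C8=C9 alkene.

Step 17
Reactants: 26 12-iodo-13,14,15,16-tetranorlabd-8-ene-2α,6β,7α-triol
Product: 27 12-iodo-13,14,15,16-tetranorlabd-8-ene-2α,6β,7α-triyl triacetate
Conditions: Ac2O, DMAP, Et3N, CH2Cl2, rt → 35 °C
Reagents that add atoms: acetic anhydride, CC(=O)OC(C)=O
Why: DMAP-catalysed acetylation of the three secondary hydroxyls; the axial 6β-hydroxyl between the two axial methyl groups should be the slowest and sets the reaction time.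

Step 18
Reactants: 28 but-2-yn-1-ol
Product: 29 (but-2-yn-1-yloxy)(tert-butyl)dimethylsilane
Conditions: TBSCl, imidazole, CH2Cl2, rt
Reagents that add atoms: tert-butyldimethylsilyl chloride, CC(C)(C)[Si](C)(C)Cl
Why: Imidazole-promoted silylation of a primary alcohol; the silyl ether blocks alkoxide-directed hydrozirconation and is removable beside acetates.

Step 19
Reactants: 29 (but-2-yn-1-yloxy)(tert-butyl)dimethylsilane
Product: 31 tert-butyl{[(2E)-3-iodobut-2-en-1-yl]oxy}dimethylsilane, via alkenylzirconocene chloride 30 (not isolated)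
Conditions: Cp2Zr(H)Cl (2 equiv.), THF, 50 °C; I2, 0 °C
Reagents that add atoms: iodine, II
Why: Hydrozirconation–iodination: syn addition of Zr–H with excess reagent under equilibrating conditions should place zirconium on the methyl-bearing carbon remote from the silyloxymethyl group, and iodinolysis with retention gives the E-iodide (I trans to CH2O).

Step 20
Reactants: 27 12-iodo-13,14,15,16-tetranorlabd-8-ene-2α,6β,7α-triyl triacetate; 31 tert-butyl{[(2E)-3-iodobut-2-en-1-yl]oxy}dimethylsilane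
Product: 33 15-[(tert-butyldimethylsilyl)oxy]labda-8,13E-diene-2α,6β,7α-triyl triacetate, via alkylzinc iodide 32 (not isolated)
Conditions: Zn dust (TMSCl-activated), DMA, 40 °C; then 31, Pd(PPh3)4 (5 mol %), THF, rt
Reagents that add atoms: none
Why: Negishi coupling: zinc inserts into the primary C–I bond without touching the acetates, and palladium-catalysed coupling with the alkenyl iodide proceeds with retention, so the C12–C13 bond forms with the 13E geometry.

Step 21
Reactants: 33 15-[(tert-butyldimethylsilyl)oxy]labda-8,13E-diene-2α,6β,7α-triyl triacetate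
Product: 34 (2S,5S,6S,7S,10S)-15-hydroxylabda-8,13E-diene-2α,6β,7α-triyl triacetate (CNP0305346.2)
Conditions: HF·pyridine, pyridine, THF, 0 °C
Reagents that add atoms: none
Why: Buffered fluoride cleavage of the primary allylic TBS ether, conditions under which the three acetates and the allylic C7 acetate should remain untouched.

Compound list
1 | but-3-yn-1-ol | C#CCCO | starting material
2 | (but-3-yn-1-yloxy)triisopropylsilane | C#CCCO[Si](C(C)C)(C(C)C)C(C)C | intermediate
3 | 2-[(tert-butyldimethylsilyl)oxy]-N-methoxy-N-methylacetamide | CON(C)C(=O)CO[Si](C)(C)C(C)(C)C | starting material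
4 | lithium 4-[(triisopropylsilyl)oxy]but-1-yn-1-ide (lithium acetylide of 2) | [Li]C#CCCO[Si](C(C)C)(C(C)C)C(C)C | intermediate
5 | 1-[(tert-butyldimethylsilyl)oxy]-6-[(triisopropylsilyl)oxy]hex-3-yn-2-one | CC(C)(C)[Si](C)(C)OCC(=O)C#CCCO[Si](C(C)C)(C(C)C)C(C)C | intermediate
6 | (2S)-1-[(tert-butyldimethylsilyl)oxy]-6-[(triisopropylsilyl)oxy]hex-3-yn-2-ol | CC(C)(C)[Si](C)(C)OC[C@@H](O)C#CCCO[Si](C(C)C)(C(C)C)C(C)C | intermediate
7 | cyclic alkenylmagnesium alkoxide (Mg bridging C9 and O7; CH3 on C8) | CC1=C(CCO[Si](C(C)C)(C(C)C)C(C)C)[Mg]O[C@@H]1CO[Si](C)(C)C(C)(C)C | intermediate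
8 | (2S,3Z)-1-[(tert-butyldimethylsilyl)oxy]-4-iodo-3-methyl-6-[(triisopropylsilyl)oxy]hex-3-en-2-ol | CC(C)(C)[Si](C)(C)OC[C@@H](O)/C(C)=C(\I)CCO[Si](C(C)C)(C(C)C)C(C)C | intermediate
9 | (2S,3Z)-4-iodo-3-methyl-6-[(triisopropylsilyl)oxy]hex-3-ene-1,2-diol | OC[C@@H](O)/C(C)=C(\I)CCO[Si](C(C)C)(C(C)C)C(C)C | intermediate
10 | (2S,3Z)-2-hydroxy-4-iodo-3-methyl-6-[(triisopropylsilyl)oxy]hex-3-en-1-yl 2,2-dimethylpropanoate | CC(C)(C)C(=O)OC[C@@H](O)/C(C)=C(\I)CCO[Si](C(C)C)(C(C)C)C(C)C | intermediate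
11 | (2S,3Z)-4-iodo-3-methyl-2,6-bis[(triisopropylsilyl)oxy]hex-3-en-1-yl 2,2-dimethylpropanoate | CC(C)(C)C(=O)OC[C@@H](O[Si](C(C)C)(C(C)C)C(C)C)/C(C)=C(\I)CCO[Si](C(C)C)(C(C)C)C(C)C | intermediate
12 | 4-methylpent-3-en-2-one (mesityl oxide) | CC(=O)C=C(C)C | starting material
13 | prop-1-yn-1-yllithium | [Li]C#CC | starting material
14 | 9-(prop-1-yn-1-yl)-9-borabicyclo[3.3.1]nonane | CC#CB1C2CCCC1CCC2 | intermediate
15 | 9-{[(2Z)-4,4-dimethylhept-2-en-5-yn-2-yl]oxy}-9-borabicyclo[3.3.1]nonane (enol borinate) | CC#CC(C)(C)/C=C(/C)OB1C2CCCC1CCC2 | intermediate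
16 | 4,4-dimethylhept-5-yn-2-one | CC#CC(C)(C)CC(C)=O | intermediate
17 | (5Z)-4,4-dimethyl-6-(4,4,5,5-tetramethyl-1,3,2-dioxaborolan-2-yl)hept-5-en-2-one | CC(=O)CC(C)(C)/C=C(\C)B1OC(C)(C)C(C)(C)O1 | intermediate
18 | (2S,3Z,5E)-3,5,7,7-tetramethyl-9-oxo-2-[(triisopropylsilyl)oxy]-4-{2-[(triisopropylsilyl)oxy]ethyl}deca-3,5-dien-1-yl 2,2-dimethylpropanoate | CC(=O)CC(C)(C)/C=C(C)/C(CCO[Si](C(C)C)(C(C)C)C(C)C)=C(C)\[C@H](O[Si](C(C)C)(C(C)C)C(C)C)COC(=O)C(C)(C)C | intermediate
19 | lithium enolate of 18 (C1=C2–OLi) | [Li]OC(=C)CC(C)(C)/C=C(C)/C(CCO[Si](C(C)C)(C(C)C)C(C)C)=C(C)\[C@H](O[Si](C(C)C)(C(C)C)C(C)C)COC(=O)C(C)(C)C | intermediate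
20 | (2S,3Z,5E)-9-[(tert-butyldimethylsilyl)oxy]-3,5,7,7-tetramethyl-2-[(triisopropylsilyl)oxy]-4-{2-[(triisopropylsilyl)oxy]ethyl}deca-3,5,9-trien-1-yl 2,2-dimethylpropanoate | C=C(O[Si](C)(C)C(C)(C)C)CC(C)(C)/C=C(C)/C(CCO[Si](C(C)C)(C(C)C)C(C)C)=C(C)\[C@H](O[Si](C(C)C)(C(C)C)C(C)C)COC(=O)C(C)(C)C | intermediate
21 | (2S,3Z,5E)-9-[(tert-butyldimethylsilyl)oxy]-3,5,7,7-tetramethyl-2-[(triisopropylsilyl)oxy]-4-{2-[(triisopropylsilyl)oxy]ethyl}deca-3,5,9-trien-1-ol | C=C(O[Si](C)(C)C(C)(C)C)CC(C)(C)/C=C(C)/C(CCO[Si](C(C)C)(C(C)C)C(C)C)=C(C)\[C@H](O[Si](C(C)C)(C(C)C)C(C)C)CO | intermediate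
22 | (2S,3Z,5E)-9-[(tert-butyldimethylsilyl)oxy]-3,5,7,7-tetramethyl-2-[(triisopropylsilyl)oxy]-4-{2-[(triisopropylsilyl)oxy]ethyl}deca-3,5,9-trienal | C=C(O[Si](C)(C)C(C)(C)C)CC(C)(C)/C=C(C)/C(CCO[Si](C(C)C)(C(C)C)C(C)C)=C(C)\[C@H](O[Si](C(C)C)(C(C)C)C(C)C)C=O | intermediate
23 | (5S,6S,7S,10S)-6β-hydroxy-7α,12-bis[(triisopropylsilyl)oxy]-13,14,15,16-tetranorlabd-8-en-2-one | O=C1CC(C)(C)[C@@H]2[C@H](O)[C@@H](O[Si](C(C)C)(C(C)C)C(C)C)C(C)=C(CCO[Si](C(C)C)(C(C)C)C(C)C)[C@@]2(C)C1 | intermediate
24 | (2S,5S,6S,7S,10S)-7α,12-bis[(triisopropylsilyl)oxy]-13,14,15,16-tetranorlabd-8-ene-2α,6β-diol | O[C@H]1CC(C)(C)[C@@H]2[C@H](O)[C@@H](O[Si](C(C)C)(C(C)C)C(C)C)C(C)=C(CCO[Si](C(C)C)(C(C)C)C(C)C)[C@@]2(C)C1 | intermediate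
25 | (2S,5S,6S,7S,10S)-13,14,15,16-tetranorlabd-8-ene-2α,6β,7α,12-tetrol | O[C@H]1CC(C)(C)[C@@H]2[C@H](O)[C@@H](O)C(C)=C(CCO)[C@@]2(C)C1 | intermediate
26 | (2S,5S,6S,7S,10S)-12-iodo-13,14,15,16-tetranorlabd-8-ene-2α,6β,7α-triol | O[C@H]1CC(C)(C)[C@@H]2[C@H](O)[C@@H](O)C(C)=C(CCI)[C@@]2(C)C1 | intermediate
27 | (2S,5S,6S,7S,10S)-12-iodo-13,14,15,16-tetranorlabd-8-ene-2α,6β,7α-triyl triacetate | CC(=O)O[C@H]1CC(C)(C)[C@@H]2[C@H](OC(C)=O)[C@@H](OC(C)=O)C(C)=C(CCI)[C@@]2(C)C1 | intermediate
28 | but-2-yn-1-ol | CC#CCO | starting material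
29 | (but-2-yn-1-yloxy)(tert-butyl)dimethylsilane | CC#CCO[Si](C)(C)C(C)(C)C | intermediate
30 | (E)-alkenylzirconocene chloride, Zr on C3 trans to CH2O (cyclopentadienyl rings written σ-bonded) | C/C(=C\CO[Si](C)(C)C(C)(C)C)[Zr](Cl)(C1C=CC=C1)C1C=CC=C1 | intermediate
31 | tert-butyl{[(2E)-3-iodobut-2-en-1-yl]oxy}dimethylsilane | C/C(I)=C\CO[Si](C)(C)C(C)(C)C | intermediate
32 | alkylzinc iodide of 27 (Zn on C12) | CC(=O)O[C@H]1CC(C)(C)[C@@H]2[C@H](OC(C)=O)[C@@H](OC(C)=O)C(C)=C(CC[Zn]I)[C@@]2(C)C1 | intermediate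
33 | (2S,5S,6S,7S,10S)-15-[(tert-butyldimethylsilyl)oxy]labda-8,13E-diene-2α,6β,7α-triyl triacetate | CC(=O)O[C@H]1CC(C)(C)[C@@H]2[C@H](OC(C)=O)[C@@H](OC(C)=O)C(C)=C(CC/C(C)=C/CO[Si](C)(C)C(C)(C)C)[C@@]2(C)C1 | intermediate
34 | (2S,5S,6S,7S,10S)-15-hydroxylabda-8,13E-diene-2α,6β,7α-triyl triacetate | CC(=O)O[C@H]1CC(C)(C)[C@@H]2[C@H](OC(C)=O)[C@@H](OC(C)=O)C(C)=C(CC/C(C)=C/CO)[C@@]2(C)C1 | target

Total step count: 21.
Longest linear sequence: 17 steps (steps 1–6, 9–17, 20 and 21).

Steps most likely to fail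

1. Step 13 (Proposed new method). The complexed aldehyde may be attacked without discrimination of its two faces, so that the new C6 carbinol is formed in the equatorial 6α series while the ring fusion and C7 are as planned. The fallback sets C6 by reduction of a ketone, all by known reactions. It sets out from 22, whose cyclisation would then give the 6α-hydroxy ketone F1. F1 is taken through the conditions of step 14 to the 2α,6α-diol F2. The unhindered equatorial C2 hydroxyl is silylated selectively (TBSCl, imidazole, DMF, 0 °C) to the 2-O-TBS ether F3. Dess–Martin oxidation gives the 6-ketone F4. NaBH4 (MeOH, −20 °C) should deliver hydride from the α face, away from the axial C4 and C10 methyl groups, to give the 6β-alcohol F5. TBAF as in step 15 removes all three silyl groups, and the route is rejoined at tetraol 25.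

2. Step 9. Transmetalation at the tetrasubstituted alkenylpalladium iodide may be slow, so that protodeboronation of 17 and reduction of 11 compete with C9–C10 bond formation. The fallback is a copper-assisted Stille coupling. It sets out from alkyne 16, which is hydrostannylated (Bu3SnH, PdCl2(PPh3)2, THF; syn addition, tin on the less hindered methyl-bearing carbon) to the (E)-alkenylstannane F6. F6 and iodide 11 are coupled with Pd(PPh3)4, Cu(thiophene-2-carboxylate) and Ph2PO2NBu4 in DMF, and the route is rejoined at 18.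

3. Step 14. Thermodynamic control at C2 may be incomplete, or electron transfer may cleave the allylic C7–O bond. The fallback is kinetic hydride reduction followed by inversion. It sets out from 23: NaBH4 (MeOH, 0 °C) should attack from the open α face and give the axial 2β-alcohol F7. A Mitsunobu reaction with 4-nitrobenzoic acid (PPh3, DIAD, toluene) inverts C2 to the 2α-(4-nitrobenzoate) F8; the hindered axial 6β-hydroxyl should not react. K2CO3 in MeOH cleaves the ester, and the route is rejoined at 24.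

Further compounds
F1 | step 13 | 6α-hydroxy-7α,12-bis[(triisopropylsilyl)oxy]-13,14,15,16-tetranorlabd-8-en-2-one | O=C1CC(C)(C)[C@@H]2[C@@H](O)[C@@H](O[Si](C(C)C)(C(C)C)C(C)C)C(C)=C(CCO[Si](C(C)C)(C(C)C)C(C)C)[C@@]2(C)C1
F2 | step 13 | 7α,12-bis[(triisopropylsilyl)oxy]-13,14,15,16-tetranorlabd-8-ene-2α,6α-diol | O[C@H]1CC(C)(C)[C@@H]2[C@@H](O)[C@@H](O[Si](C(C)C)(C(C)C)C(C)C)C(C)=C(CCO[Si](C(C)C)(C(C)C)C(C)C)[C@@]2(C)C1
F3 | step 13 | 2α-[(tert-butyldimethylsilyl)oxy]-7α,12-bis[(triisopropylsilyl)oxy]-13,14,15,16-tetranorlabd-8-en-6α-ol | CC(C)(C)[Si](C)(C)O[C@H]1CC(C)(C)[C@@H]2[C@@H](O)[C@@H](O[Si](C(C)C)(C(C)C)C(C)C)C(C)=C(CCO[Si](C(C)C)(C(C)C)C(C)C)[C@@]2(C)C1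
F4 | step 13 | 2α-[(tert-butyldimethylsilyl)oxy]-7α,12-bis[(triisopropylsilyl)oxy]-13,14,15,16-tetranorlabd-8-en-6-one | CC(C)(C)[Si](C)(C)O[C@H]1CC(C)(C)[C@@H]2C(=O)[C@@H](O[Si](C(C)C)(C(C)C)C(C)C)C(C)=C(CCO[Si](C(C)C)(C(C)C)C(C)C)[C@@]2(C)C1
F5 | step 13 | 2α-[(tert-butyldimethylsilyl)oxy]-7α,12-bis[(triisopropylsilyl)oxy]-13,14,15,16-tetranorlabd-8-en-6β-ol | CC(C)(C)[Si](C)(C)O[C@H]1CC(C)(C)[C@@H]2[C@H](O)[C@@H](O[Si](C(C)C)(C(C)C)C(C)C)C(C)=C(CCO[Si](C(C)C)(C(C)C)C(C)C)[C@@]2(C)C1
F6 | step 9 | (5E)-4,4-dimethyl-6-(tributylstannyl)hept-5-en-2-one | CC(=O)CC(C)(C)/C=C(\C)[Sn](CCCC)(CCCC)CCCC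
F7 | step 14 | 7α,12-bis[(triisopropylsilyl)oxy]-13,14,15,16-tetranorlabd-8-ene-2β,6β-diol | O[C@@H]1CC(C)(C)[C@@H]2[C@H](O)[C@@H](O[Si](C(C)C)(C(C)C)C(C)C)C(C)=C(CCO[Si](C(C)C)(C(C)C)C(C)C)[C@@]2(C)C1
F8 | step 14 | 6β-hydroxy-7α,12-bis[(triisopropylsilyl)oxy]-13,14,15,16-tetranorlabd-8-en-2α-yl 4-nitrobenzoate | O=C(O[C@H]1CC(C)(C)[C@@H]2[C@H](O)[C@@H](O[Si](C(C)C)(C(C)C)C(C)C)C(C)=C(CCO[Si](C(C)C)(C(C)C)C(C)C)[C@@]2(C)C1)c1ccc(cc1)[N+](=O)[O-]
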